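**Plan**

1. Retrosynthetic cuts: (a) C3=C4 by ring-closing metathesis; (b) the lactone C19–O bond and the diene arm (C4–C5, C5=C6, C6–C7) back to a C7 acyl group; (c) C8–C9 by aldol union of a ring-A aldehyde with an L-malic acid unit (C7, C8, C17–C19); (d) C1–C2 by aldol with acrolein; (e) ring A into the diene C13=C14–C1=C10 and the alkyne C11≡C12.
2. Enabling feature: ring A (C1, C10–C14) has oxygen at C14 next to quaternary C1 and, across the ring, the C11(CH3)–C12 epoxide. It is a masked 1-silyloxycyclohexa-1,4-diene, the [4+2] adduct of a 2-silyloxydiene and a propyne equivalent, and the C14=C1 enol ether left by the cycloaddition is the regiodefined enolate needed to build C1.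
3. Forward order: ring A (steps 1–6), C1/C2/C14 (7–8), C8–C9 union (15), C7 arm and lactone (16–21), epoxide and acetates (22–24), ten-membered ring last (25), release of C16–OH (26).
4. Stereochemistry: C10 from the chiral amine catalyst; C1 anti to the C10 arm; C2 from the open aldol transition state; C14 by 1,3-syn reduction; C17 and C8 from L-malic acid (anti methylation, retentive dioxolanone aldol); C9 Felkin–Anh; C7 by chelation-controlled reduction; C11/C12 by α-face epoxidation; alkene geometries from anti hydroiodination and ring strain.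

Key step: step 4

Remark (locants): C1–C20 are the skeleton positions of the target. Ring A = C1, C10, C11, C12, C13, C14 (C15 = CH3 on C1, C20 = CH3 on C11); ten-membered ring = C1–C10 (C16 = CH2OH on C5); lactone = O, C7, C8, C17 (C18 = CH3), C19. α = face of ring A opposite to CH3-15.
Remark (abbreviations): TBS = tert-butyldimethylsilyl; PMB = 4-methoxybenzyl; A-yl = (4R,4aR,5S,8aS)-2,2-di-tert-butyl-4-ethenyl-4a,6-dimethyl-4a,5,8,8a-tetrahydro-4H-1,3,2-benzodioxasilin-5-yl (ring A with its C2/C14 diol tied as the di-tert-butylsilylene).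
Remark (catalyst): the imidazolidinone enantiomer in step 4 is chosen to deliver 7.
Remark (assumption): ylide 2 is taken as a catalogue compound.

**Route**

Step 1
Reactants: 1 2-(TBS-oxy)acetaldehyde; 2 3-(triphenyl-λ5-phosphanylidene)butan-2-one
Product: 3 (3E)-5-(TBS-oxy)-3-methylpent-3-en-2-one
Conditions: PhMe, 80 °C
Reagents that add atoms: none
Why: Wittig olefination with a stabilised α-branched ylide should give the (E)-trisubstituted enone (CH2OTBS trans to acetyl), the geometry that later puts C9 on the outside of the diene.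

Step 2
Reactants: 3 (3E)-5-(TBS-oxy)-3-methylpent-3-en-2-one
Product: 4 (3E)-2,5-bis(TBS-oxy)-3-methylpenta-1,3-diene
Conditions: TBSOTf, Et3N, CH2Cl2, 0 °C
Reagents that add atoms: tert-butyldimethylsilyl trifluoromethanesulfonate CC(C)(C)[Si](C)(C)OS(=O)(=O)C(F)(F)F
Why: Soft enolisation and O-silylation of a methyl ketone (silyl dienol ether formation) should deprotonate only the acetyl methyl group and leave the (E)-alkene untouched.

Step 3
Reactants: 5 3,3-diethoxyprop-1-yne
Product: 6 prop-2-ynal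
Conditions: H2O, H2SO4 (cat.), 50 °C, distilled into Et2O
Reagents that add atoms: water O
Why: Acid-catalysed acetal hydrolysis should release the volatile ynal, which is used at once as an ethereal solution.

Step 4
Reactants: 4 (3E)-2,5-bis(TBS-oxy)-3-methylpenta-1,3-diene; 6 prop-2-ynal
Product: 7 (6R)-4-(TBS-oxy)-6-[(TBS-oxy)methyl]-5-methylcyclohexa-1,4-diene-1-carbaldehyde
Conditions: cis-5-benzyl-2-tert-butyl-3-methylimidazolidin-4-one·CF3CO2H (20 mol%, the enantiomer that gives the (6R) aldehyde), H2O (1 equiv), Et2O, −40 °C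
Reagents that add atoms: none
Why: Proposed new method: the amine condenses with 6 to an alkynyl iminium ion whose β-carbon C12 is attacked by the enol-ether terminus C13 of s-cis 4 while the α-carbon C11 closes onto C10 in an asynchronous [4+2], and hydrolysis of the resulting dienyl iminium releases 7 and the amine; the closest known reaction types are the imidazolidinone-catalysed enantioselective Diels–Alder reaction of propynal with 2-vinylindoles and the thermal cycloadditions of 2-silyloxydienes with propiolates. Ring A (C1, C10–C14) closes by intermolecular [4+2] cycloaddition of the diene C13=C14–C1=C10 with the dienophile C11≡C12, which leaves the C11=C12 alkene and the C14=C1 silyl enol ether. The only new stereocentre, C10, should be set by the catalyst, whose benzyl group shields one face of the iminium so that the diene adds to the open face with its C10 arm turned away from the tert-butyl group. The step needs C13 to bond to C12 and C10 to C11, which is secured by the 2-silyloxy group (C13 is the nucleophilic terminus) and reinforced by the C10 substituent (ortho/para rule). It also needs attack at the β-carbon only, which the iminium secures by masking the formyl carbon against Mukaiyama aldol addition. The (E)-geometry of C1=C10 keeps the s-cis conformer accessible, and the cold, buffered conditions should let the TBS enol ether survive.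

Step 5
Reactants: 7 (6R)-4-(TBS-oxy)-6-[(TBS-oxy)methyl]-5-methylcyclohexa-1,4-diene-1-carbaldehyde
Product: 8 [(6S)-4-(TBS-oxy)-6-[(TBS-oxy)methyl]-5-methylcyclohexa-1,4-dien-1-yl]methanol
Conditions: iBu2AlH, CH2Cl2, −78 °C
Reagents that add atoms: none
Why: 1,2-Reduction of the enal by the aluminium hydride at low temperature should spare both silyl groups and remove the aldehyde before it can aromatise or act as an aldol acceptor (same spatial arrangement at C10; the descriptor changes by priority only).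

Step 6
Reactants: 8 [(6S)-4-(TBS-oxy)-6-[(TBS-oxy)methyl]-5-methylcyclohexa-1,4-dien-1-yl]methanol
Product: 10 (3S)-1-(TBS-oxy)-3-[(TBS-oxy)methyl]-2,4-dimethylcyclohexa-1,4-diene, via allylic methanesulfonate 9 (not isolated)
Conditions: MsCl, Et3N, CH2Cl2, −40 °C; then LiEt3BH, THF, −78 to 0 °C
Reagents that add atoms: none
Why: Sulfonylation followed by SN2 hydride displacement (deoxygenation of a primary allylic alcohol) should turn C20 into the methyl group, attack at the unhindered primary carbon outrunning SN2′ delivery to ring carbon C12.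

Step 7
Reactants: 10 (3S)-1-(TBS-oxy)-3-[(TBS-oxy)methyl]-2,4-dimethylcyclohexa-1,4-diene; 11 prop-2-enal
Product: 12 (2S,3S)-3-[(TBS-oxy)methyl]-2-[(1R)-1-hydroxyprop-2-en-1-yl]-2,4-dimethylcyclohex-4-en-1-one
Conditions: BF3·OEt2, CH2Cl2, −78 °C
Reagents that add atoms: none
Why: Mukaiyama aldol addition of the regiodefined silyl enol ether should create quaternary C1 with the aldehyde entering anti to the C10 CH2OTBS arm (C2 trans to C9), and the open antiperiplanar transition state, with the vinyl group gauche to the C1 methyl and not to branched C10, should favour the (R) carbinol at C2.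

Step 8
Reactants: 12 (2S,3S)-3-[(TBS-oxy)methyl]-2-[(1R)-1-hydroxyprop-2-en-1-yl]-2,4-dimethylcyclohex-4-en-1-one
Product: 13 (1S,5S,6R)-5-[(TBS-oxy)methyl]-6-[(1R)-1-hydroxyprop-2-en-1-yl]-4,6-dimethylcyclohex-3-en-1-ol
Conditions: Et2BOMe, NaBH4, THF/MeOH (4:1), −78 °C
Reagents that add atoms: none
Why: Narasaka–Prasad reduction, in which external hydride attacks the six-membered boron chelate of the β-hydroxy ketone, should give the 1,3-syn diol and so set C14 (OH α, trans to CH3-15).

Step 9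
Reactants: 13 (1S,5S,6R)-5-[(TBS-oxy)methyl]-6-[(1R)-1-hydroxyprop-2-en-1-yl]-4,6-dimethylcyclohex-3-en-1-ol
Product: 14 (4R,4aR,5S,8aS)-2,2-di-tert-butyl-5-[(TBS-oxy)methyl]-4-ethenyl-4a,6-dimethyl-4a,5,8,8a-tetrahydro-4H-1,3,2-benzodioxasiline
Conditions: tBu2Si(OTf)2, 2,6-lutidine, CH2Cl2, 0 °C
Reagents that add atoms: di-tert-butylsilyl bis(trifluoromethanesulfonate) CC(C)(C)[Si](OS(=O)(=O)C(F)(F)F)(OS(=O)(=O)C(F)(F)F)C(C)(C)C
Why: Silylene protection of the syn-1,3-diol should close the six-membered dioxasilinane and mask C2–OH and C14–OH with one fluoride-labile group.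

Step 10
Reactants: 14 (4R,4aR,5S,8aS)-2,2-di-tert-butyl-5-[(TBS-oxy)methyl]-4-ethenyl-4a,6-dimethyl-4a,5,8,8a-tetrahydro-4H-1,3,2-benzodioxasiline
Product: 15 (A-yl)methanol
Conditions: camphorsulfonic acid (10 mol%), MeOH/CH2Cl2, 0 °C
Reagents that add atoms: none
Why: Acid-catalysed methanolysis should remove the unhindered primary TBS ether while the di-tert-butylsilylene of the hindered diol survives.

Step 11
Reactants: 15 (A-yl)methanol
Product: 16 A-yl carbaldehyde [(4R,4aR,5S,8aS)-2,2-di-tert-butyl-4-ethenyl-4a,6-dimethyl-4a,5,8,8a-tetrahydro-4H-1,3,2-benzodioxasiline-5-carbaldehyde]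
Conditions: Dess–Martin periodinane, NaHCO3, CH2Cl2, 0 °C
Reagents that add atoms: none
Why: Dess–Martin oxidation under buffered, base-free conditions should give the β,γ-unsaturated aldehyde without epimerising C10 or moving the alkene into conjugation; it is used crude.

Step 12
Reactants: 17 dimethyl (2S)-2-hydroxybutanedioate
Product: 19 dimethyl (2S,3R)-2-hydroxy-3-methylbutanedioate, via dilithium alkoxide enolate 18 (not isolated)
Conditions: LiN(iPr)2 (2.2 equiv), THF, −78 to −20 °C; then MeI, −78 °C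
Reagents that add atoms: iodomethane CI
Why: Fráter–Seebach alkylation of the chelated dilithium alkoxide enolate should methylate anti to the C–O bond and give the (2S,3R) diastereomer, which sets C17.

Step 13
Reactants: 19 dimethyl (2S,3R)-2-hydroxy-3-methylbutanedioate
Product: 20 (2S,3R)-2-hydroxy-3-methylbutanedioic acid
Conditions: KOH, MeOH/H2O, rt; then aq. HCl
Reagents that add atoms: potassium hydroxide [K+].[OH-]
Why: Ester saponification at room temperature should give the diacid without epimerising the carboxylate-protected C17.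

Step 14
Reactants: 20 (2S,3R)-2-hydroxy-3-methylbutanedioic acid; 21 2,2-dimethylpropanal
Product: 22 (2R)-2-[(2S,4S)-2-tert-butyl-5-oxo-1,3-dioxolan-4-yl]propanoic acid
Conditions: TsOH (cat.), H2SO4 (cat.), pentane, reflux, water separator
Reagents that add atoms: none
Why: Acetalisation of the α-hydroxy acid should give the thermodynamic cis-2-tert-butyl-1,3-dioxolan-4-one, which stores the C8 configuration in the new acetal centre (self-regeneration of stereocentres) and leaves the C19 carboxyl free.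

Step 15
Reactants: 22 (2R)-2-[(2S,4S)-2-tert-butyl-5-oxo-1,3-dioxolan-4-yl]propanoic acid; 16 A-yl carbaldehyde
Product: 25 (2R)-2-[(2S,4R)-2-tert-butyl-4-[(R)-(TBS-oxy)(A-yl)methyl]-5-oxo-1,3-dioxolan-4-yl]propanoic acid, via dilithium enolate 23 (not isolated), via aldol hydroxy acid 24 (not isolated)
Conditions: LiN(SiMe3)2 (2.2 equiv), THF, −78 °C; 16; then TBSOTf, −78 to −20 °C; aq. citric acid
Reagents that add atoms: tert-butyldimethylsilyl trifluoromethanesulfonate CC(C)(C)[Si](C)(C)OS(=O)(=O)C(F)(F)F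
Why: Aldol addition of the dioxolanone enolate should take place on the face anti to the tert-butyl group, so that C9 replaces H-8 with retention (quaternary C8), and in the Felkin–Anh sense anti to quaternary C1 of the aldehyde (C9); the carboxylate blocks enolisation at C17, and silylation in the flask stops retro-aldol and lactonisation of C9–OH onto C19.

Step 16
Reactants: 25 (2R)-2-[(2S,4R)-2-tert-butyl-4-[(R)-(TBS-oxy)(A-yl)methyl]-5-oxo-1,3-dioxolan-4-yl]propanoic acid
Product: 26 (2R,3R,4R)-4-(TBS-oxy)-3-hydroxy-3-[methoxy(methyl)carbamoyl]-2-methyl-4-(A-yl)butanoic acid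
Conditions: MeNH(OMe)·HCl, iPrMgCl, THF, −20 to 0 °C
Reagents that add atoms: N,O-dimethylhydroxylamine hydrochloride CNOC.Cl
Why: Aminolysis of the activated acylal carbonyl by the magnesium amide should give the Weinreb amide at C7, release pivalaldehyde and free the tertiary C8 hydroxyl, with the C19 carboxylate inert.

Step 17
Reactants: 27 prop-2-yn-1-ol
Product: 28 1-methoxy-4-[(prop-2-yn-1-yloxy)methyl]benzene
Conditions: NaH, 4-methoxybenzyl chloride, Bu4NI (cat.), THF, 0 °C to rt
Reagents that add atoms: 4-methoxybenzyl chloride COc1ccc(CCl)cc1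
Why: Williamson ether synthesis should give the PMB ether that will carry C5, C6 and C16.

Step 18
Reactants: 26 (2R,3R,4R)-4-(TBS-oxy)-3-hydroxy-3-[methoxy(methyl)carbamoyl]-2-methyl-4-(A-yl)butanoic acid; 28 1-methoxy-4-[(prop-2-yn-1-yloxy)methyl]benzene
Product: 30 (2R,3R)-3-[(R)-(TBS-oxy)(A-yl)methyl]-3-hydroxy-7-(PMB-oxy)-2-methyl-4-oxohept-5-ynoic acid, via lithium acetylide 29 (not isolated)
Conditions: 28 (4.2 equiv), n-BuLi, THF, −78 °C; then 26, −78 to −30 °C; AcOH, −78 °C
Reagents that add atoms: none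
Why: Acetylide addition to the Weinreb amide should stop at the chelated tetrahedral intermediate and give the ynone on cold acidic quench, which also prevents 5-endo cyclisation of the C8 alkoxide onto the ynone.

Step 19
Reactants: 30 (2R,3R)-3-[(R)-(TBS-oxy)(A-yl)methyl]-3-hydroxy-7-(PMB-oxy)-2-methyl-4-oxohept-5-ynoic acid
Product: 31 (2R,3R,5Z)-3-[(R)-(TBS-oxy)(A-yl)methyl]-3-hydroxy-6-iodo-7-(PMB-oxy)-2-methyl-4-oxohept-5-enoic acid
Conditions: NaI, AcOH, rt
Reagents that add atoms: sodium iodide [Na+].[I-]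
Why: Conjugate hydroiodination of the ynone proceeds by anti addition and should give the (Z)-β-iodo enone, fixing the C5=C6 geometry with C7 cis to the site of the future C4.

Step 20
Reactants: 31 (2R,3R,5Z)-3-[(R)-(TBS-oxy)(A-yl)methyl]-3-hydroxy-6-iodo-7-(PMB-oxy)-2-methyl-4-oxohept-5-enoic acid; 32 tributyl(ethenyl)stannane
Product: 33 (2R,3R,5E)-3-[(R)-(TBS-oxy)(A-yl)methyl]-3-hydroxy-6-[(PMB-oxy)methyl]-2-methyl-4-oxoocta-5,7-dienoic acid
Conditions: Pd2(dba)3 (5 mol%), AsPh3 (20 mol%), CuI (10 mol%), N-methylpyrrolidone, rt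
Reagents that add atoms: none
Why: Stille coupling with retention of alkene geometry should install the vinyl group (C4 and the carbon lost in step 25) cis to C7.

Step 21
Reactants: 33 (2R,3R,5E)-3-[(R)-(TBS-oxy)(A-yl)methyl]-3-hydroxy-6-[(PMB-oxy)methyl]-2-methyl-4-oxoocta-5,7-dienoic acid
Product: 35 (3R,4S,5S)-4-[(R)-(TBS-oxy)(A-yl)methyl]-4-hydroxy-3-methyl-5-[(1E)-2-[(PMB-oxy)methyl]buta-1,3-dien-1-yl]oxolan-2-one, via dihydroxy acid 34 (not isolated)
Conditions: Zn(BH4)2, Et2O, −30 °C; aq. NH4Cl; then pyridinium p-toluenesulfonate (cat.), PhMe, 40 °C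
Reagents that add atoms: none
Why: Chelation-controlled 1,2-reduction of the α-hydroxy ketone, with hydride attacking the zinc chelate anti to the bulky C9 arm, should give the 7,8-anti diol and set C7, and the γ-hydroxy acid then closes to the five-membered lactone.

Step 22
Reactants: 35 (3R,4S,5S)-4-[(R)-(TBS-oxy)(A-yl)methyl]-4-hydroxy-3-methyl-5-[(1E)-2-[(PMB-oxy)methyl]buta-1,3-dien-1-yl]oxolan-2-one
Product: 36 11α,12α-epoxide of 35
Conditions: mCPBA, NaHCO3, CH2Cl2, 0 °C
Reagents that add atoms: 3-chloroperoxybenzoic acid OOC(=O)c1cccc(Cl)c1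
Why: Prilezhaev epoxidation should select the electron-rich trisubstituted ring alkene over the oxygen-flanked diene and the terminal vinyl group, and attack the α face, anti to axial CH3-15 and to the C9 arm with its OTBS group on allylic C10, setting C11 and C12.

Step 23
Reactants: 36 11α,12α-epoxide of 35
Product: 37 desilylated epoxy lactone (C2–OH, C9–OH, C14–OH and C8–OH free, C16–OPMB)
Conditions: HF·pyridine, pyridine, THF, 0 °C to rt
Reagents that add atoms: none
Why: Fluoride cleavage should remove the silylene and the C9 TBS ether in one operation, and buffered HF·pyridine is tolerated by trisubstituted epoxides and lactones.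

Step 24
Reactants: 37 desilylated epoxy lactone
Product: 38 2,9,14-triacetate of 37
Conditions: Ac2O, pyridine, 4-(dimethylamino)pyridine (cat.), CH2Cl2, 0 °C to rt
Reagents that add atoms: acetic anhydride CC(=O)OC(C)=O
Why: Nucleophile-catalysed acetylation should esterify the three secondary alcohols and leave the hindered tertiary C8–OH of the β-hydroxy lactone free.

Step 25
Reactants: 38 2,9,14-triacetate of 37
Product: 39 16-O-PMB ether of the target
Conditions: second-generation Grubbs catalyst RuCl2(=CHPh)(H2IMes)(PCy3) (10 mol%), PhMe (1 mM), 80 °C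
Reagents that add atoms: none
Why: Ring-closing metathesis, with the ruthenium carbene loading on the terminal vinyl of the diene and closing onto the C2 vinyl group, should form C3=C4, whose (Z) geometry is enforced by the ten-membered ring, while the trisubstituted C5=C6 stays out of the catalytic cycle.

Step 26
Reactants: 39 16-O-PMB ether of the target
Product: 40 target compound
Conditions: 2,3-dichloro-5,6-dicyano-1,4-benzoquinone (DDQ), CH2Cl2/pH 7 buffer, 0 °C
Reagents that add atoms: none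
Why: Oxidative cleavage of the PMB ether under buffered conditions should free C16–OH without touching the acetates, the epoxide, the lactone or the diene.

**Compound list**

1 | 2-(TBS-oxy)acetaldehyde | O=CCO[Si](C)(C)C(C)(C)C | starting material
2 | 3-(triphenyl-λ5-phosphanylidene)butan-2-one | CC(=O)C(C)=P(c1ccccc1)(c1ccccc1)c1ccccc1 | starting material
3 | (3E)-5-(TBS-oxy)-3-methylpent-3-en-2-one | CC(=O)/C(C)=C/CO[Si](C)(C)C(C)(C)C | intermediate
4 | (3E)-2,5-bis(TBS-oxy)-3-methylpenta-1,3-diene | C=C(O[Si](C)(C)C(C)(C)C)/C(C)=C/CO[Si](C)(C)C(C)(C)C | intermediate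
5 | 3,3-diethoxyprop-1-yne | C#CC(OCC)OCC | starting material
6 | prop-2-ynal | C#CC=O | intermediate
7 | (6R)-4-(TBS-oxy)-6-[(TBS-oxy)methyl]-5-methylcyclohexa-1,4-diene-1-carbaldehyde | O=CC1=CCC(O[Si](C)(C)C(C)(C)C)=C(C)[C@H]1CO[Si](C)(C)C(C)(C)C | intermediate
8 | [(6S)-4-(TBS-oxy)-6-[(TBS-oxy)methyl]-5-methylcyclohexa-1,4-dien-1-yl]methanol | OCC1=CCC(O[Si](C)(C)C(C)(C)C)=C(C)[C@H]1CO[Si](C)(C)C(C)(C)C | intermediate
9 | methanesulfonate of 8 | CS(=O)(=O)OCC1=CCC(O[Si](C)(C)C(C)(C)C)=C(C)[C@H]1CO[Si](C)(C)C(C)(C)C | intermediate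
10 | (3S)-1-(TBS-oxy)-3-[(TBS-oxy)methyl]-2,4-dimethylcyclohexa-1,4-diene | CC1=CCC(O[Si](C)(C)C(C)(C)C)=C(C)[C@H]1CO[Si](C)(C)C(C)(C)C | intermediate
11 | prop-2-enal | C=CC=O | starting material
12 | (2S,3S)-3-[(TBS-oxy)methyl]-2-[(1R)-1-hydroxyprop-2-en-1-yl]-2,4-dimethylcyclohex-4-en-1-one | O=C1CC=C(C)[C@H](CO[Si](C)(C)C(C)(C)C)[C@@]1(C)[C@H](O)C=C | intermediate
13 | (1S,5S,6R)-5-[(TBS-oxy)methyl]-6-[(1R)-1-hydroxyprop-2-en-1-yl]-4,6-dimethylcyclohex-3-en-1-ol | O[C@H]1CC=C(C)[C@H](CO[Si](C)(C)C(C)(C)C)[C@@]1(C)[C@H](O)C=C | intermediate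
14 | (4R,4aR,5S,8aS)-2,2-di-tert-butyl-5-[(TBS-oxy)methyl]-4-ethenyl-4a,6-dimethyl-4a,5,8,8a-tetrahydro-4H-1,3,2-benzodioxasiline | C=C[C@H]1O[Si](C(C)(C)C)(C(C)(C)C)O[C@H]2CC=C(C)[C@H](CO[Si](C)(C)C(C)(C)C)[C@@]12C | intermediate
15 | (A-yl)methanol | C=C[C@H]1O[Si](C(C)(C)C)(C(C)(C)C)O[C@H]2CC=C(C)[C@H](CO)[C@@]12C | intermediate
16 | A-yl carbaldehyde | C=C[C@H]1O[Si](C(C)(C)C)(C(C)(C)C)O[C@H]2CC=C(C)[C@H](C=O)[C@@]12C | intermediate
17 | dimethyl (2S)-2-hydroxybutanedioate | COC(=O)C[C@H](O)C(=O)OC | starting material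
18 | dilithium alkoxide enolate of 17 | [Li+].[Li+].COC([O-])=C[C@H]([O-])C(=O)OC | intermediate
19 | dimethyl (2S,3R)-2-hydroxy-3-methylbutanedioate | COC(=O)[C@H](C)[C@H](O)C(=O)OC | intermediate
20 | (2S,3R)-2-hydroxy-3-methylbutanedioic acid | OC(=O)[C@H](C)[C@H](O)C(O)=O | intermediate
21 | 2,2-dimethylpropanal | CC(C)(C)C=O | starting material
22 | (2R)-2-[(2S,4S)-2-tert-butyl-5-oxo-1,3-dioxolan-4-yl]propanoic acid | OC(=O)[C@H](C)[C@@H]1O[C@H](C(C)(C)C)OC1=O | intermediate
23 | dilithium enolate carboxylate of 22 | [Li+].[Li+].[O-]C(=O)[C@H](C)C1=C([O-])O[C@@H](C(C)(C)C)O1 | intermediate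
24 | (2R)-2-[(2S,4R)-2-tert-butyl-4-[(R)-hydroxy(A-yl)methyl]-5-oxo-1,3-dioxolan-4-yl]propanoic acid | C=C[C@H]1O[Si](C(C)(C)C)(C(C)(C)C)O[C@H]2CC=C(C)[C@H]([C@@H](O)[C@]3(O[C@H](C(C)(C)C)OC3=O)[C@@H](C)C(O)=O)[C@@]12C | intermediate
25 | (2R)-2-[(2S,4R)-2-tert-butyl-4-[(R)-(TBS-oxy)(A-yl)methyl]-5-oxo-1,3-dioxolan-4-yl]propanoic acid | C=C[C@H]1O[Si](C(C)(C)C)(C(C)(C)C)O[C@H]2CC=C(C)[C@H]([C@@H](O[Si](C)(C)C(C)(C)C)[C@]3(O[C@H](C(C)(C)C)OC3=O)[C@@H](C)C(O)=O)[C@@]12C | intermediate
26 | (2R,3R,4R)-4-(TBS-oxy)-3-hydroxy-3-[methoxy(methyl)carbamoyl]-2-methyl-4-(A-yl)butanoic acid | C=C[C@H]1O[Si](C(C)(C)C)(C(C)(C)C)O[C@H]2CC=C(C)[C@H]([C@@H](O[Si](C)(C)C(C)(C)C)[C@@](O)(C(=O)N(C)OC)[C@@H](C)C(O)=O)[C@@]12C | intermediate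
27 | prop-2-yn-1-ol | C#CCO | starting material
28 | 1-methoxy-4-[(prop-2-yn-1-yloxy)methyl]benzene | C#CCOCc1ccc(OC)cc1 | intermediate
29 | lithium acetylide of 28 | [Li+].[C-]#CCOCc1ccc(OC)cc1 | intermediate
30 | (2R,3R)-3-[(R)-(TBS-oxy)(A-yl)methyl]-3-hydroxy-7-(PMB-oxy)-2-methyl-4-oxohept-5-ynoic acid | C=C[C@H]1O[Si](C(C)(C)C)(C(C)(C)C)O[C@H]2CC=C(C)[C@H]([C@@H](O[Si](C)(C)C(C)(C)C)[C@@](O)(C(=O)C#CCOCc3ccc(OC)cc3)[C@@H](C)C(O)=O)[C@@]12C | intermediate
31 | (2R,3R,5Z)-3-[(R)-(TBS-oxy)(A-yl)methyl]-3-hydroxy-6-iodo-7-(PMB-oxy)-2-methyl-4-oxohept-5-enoic acid | C=C[C@H]1O[Si](C(C)(C)C)(C(C)(C)C)O[C@H]2CC=C(C)[C@H]([C@@H](O[Si](C)(C)C(C)(C)C)[C@@](O)(C(=O)/C=C(\I)COCc3ccc(OC)cc3)[C@@H](C)C(O)=O)[C@@]12C | intermediate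
32 | tributyl(ethenyl)stannane | C=C[Sn](CCCC)(CCCC)CCCC | starting material
33 | (2R,3R,5E)-3-[(R)-(TBS-oxy)(A-yl)methyl]-3-hydroxy-6-[(PMB-oxy)methyl]-2-methyl-4-oxoocta-5,7-dienoic acid | C=C[C@H]1O[Si](C(C)(C)C)(C(C)(C)C)O[C@H]2CC=C(C)[C@H]([C@@H](O[Si](C)(C)C(C)(C)C)[C@@](O)(C(=O)/C=C(\C=C)COCc3ccc(OC)cc3)[C@@H](C)C(O)=O)[C@@]12C | intermediate
34 | (2R,3S,4S,5E)-3-[(R)-(TBS-oxy)(A-yl)methyl]-3,4-dihydroxy-6-[(PMB-oxy)methyl]-2-methylocta-5,7-dienoic acid | C=C[C@H]1O[Si](C(C)(C)C)(C(C)(C)C)O[C@H]2CC=C(C)[C@H]([C@@H](O[Si](C)(C)C(C)(C)C)[C@@](O)([C@@H](O)/C=C(\C=C)COCc3ccc(OC)cc3)[C@@H](C)C(O)=O)[C@@]12C | intermediate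
35 | (3R,4S,5S)-4-[(R)-(TBS-oxy)(A-yl)methyl]-4-hydroxy-3-methyl-5-[(1E)-2-[(PMB-oxy)methyl]buta-1,3-dien-1-yl]oxolan-2-one | C=C[C@H]1O[Si](C(C)(C)C)(C(C)(C)C)O[C@H]2CC=C(C)[C@H]([C@@H](O[Si](C)(C)C(C)(C)C)[C@@]3(O)[C@H](/C=C(\C=C)COCc4ccc(OC)cc4)OC(=O)[C@@H]3C)[C@@]12C | intermediate
36 | 11α,12α-epoxide of 35 (epoxide oxygen trans to CH3-15 and to the C9 arm) | C=C[C@H]1O[Si](C(C)(C)C)(C(C)(C)C)O[C@H]2C[C@H]3O[C@@]3(C)[C@H]([C@@H](O[Si](C)(C)C(C)(C)C)[C@@]4(O)[C@H](/C=C(\C=C)COCc5ccc(OC)cc5)OC(=O)[C@@H]4C)[C@@]12C | intermediate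
37 | desilylated epoxy lactone (C2–OH, C9–OH, C14–OH, C8–OH free; C16–OPMB; seco at C3/C4) | O[C@H]1C[C@H]2O[C@@]2(C)[C@H]([C@@H](O)[C@@]3(O)[C@H](/C=C(\C=C)COCc4ccc(OC)cc4)OC(=O)[C@@H]3C)[C@@]1(C)[C@H](O)C=C | intermediate
38 | 2,9,14-triacetate of 37 | CC(=O)O[C@H]1C[C@H]2O[C@@]2(C)[C@H]([C@@H](OC(C)=O)[C@@]3(O)[C@H](/C=C(\C=C)COCc4ccc(OC)cc4)OC(=O)[C@@H]3C)[C@@]1(C)[C@H](OC(C)=O)C=C | intermediate
39 | 16-O-PMB ether of the target | CC(=O)O[C@H]1C[C@H]2O[C@@]2(C)[C@@H]2[C@@H](OC(C)=O)[C@@]3(O)[C@H](/C=C(COCc4ccc(OC)cc4)\C=C/[C@@H](OC(C)=O)[C@@]12C)OC(=O)[C@@H]3C | intermediate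
40 | target compound (1R,2R,7S,8S,9R,10S,11S,12R,14S,17R; 3Z,5E) | CC(=O)O[C@H]1C[C@H]2O[C@@]2(C)[C@@H]2[C@@H](OC(C)=O)[C@@]3(O)[C@H](/C=C(CO)\C=C/[C@@H](OC(C)=O)[C@@]12C)OC(=O)[C@@H]3C | target

**Step count and risks**

Total: 26 steps (steps 3, 12–14 and 17 are on side branches). Longest linear sequence: 21 steps (1, 2, 4–11, 15, 16, 18–26).

Steps most likely to fail:

1. Step 4 (Proposed new method). The stepwise pathway may stop after the first C–C bond through loss of the silyl group (open-chain Michael adduct). The product enol ether may add to a second iminium ion, enantiofacial discrimination may be poor, or the 1,4-diene may aromatise. Fallback (known chemistry), setting out from 4 and coming back at 8: thermal Diels–Alder reaction of 4 with methyl propiolate (PhMe, 110 °C) should give, with the same ortho/para regiochemistry, the racemic methyl ester F1. Reduction with iBu2AlH gives the racemic alcohol F2. F2 is separated into its enantiomers by preparative chromatography on a chiral stationary phase, and the (S) enantiomer is 8, which enters step 6; steps 3 and 5 are then not needed.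

2. Step 15. Addition may be slow or reversible because a fully substituted enolate carbon must bond to a branched, neopentyl-type aldehyde. The enolate may instead deprotonate the β,γ-unsaturated aldehyde at C10, with epimerisation or alkene migration. Fallback, setting out from 16 and coming back at 25: Pinnick oxidation of 16 (NaClO2, NaH2PO4, 2-methylbut-2-ene) gives the A-yl carboxylic acid F3, which 1,1′-carbonyldiimidazole converts into the acyl imidazolide F4. Irreversible C-acylation of enolate 23 with F4, again anti to the tert-butyl group, gives the β-keto dioxolanone acid F5. Reduction of its C9 ketone with LiBH(sBu)3 at −78 °C, under polar Felkin–Anh control by the C8–O bond, should give hydroxy acid 24, and silylation (TBSOTf, 2,6-lutidine) gives 25.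

3. Step 25. Intermolecular metathesis may outrun closure of the strained ten-membered ring, and the catalyst may load slowly on the hindered allylic acetate alkene. Fallback, setting out from 35 and coming back at 39: the ring is closed earlier, on 35, where the silylene ring ties C2–O to C14–O and the alkene is an allylic silyl ether. Metathesis with the same ruthenium catalyst should give the silylene-bridged macrocyclic lactone F6. Epoxidation with mCPBA gives its 11α,12α-epoxide F7, HF·pyridine gives the macrocyclic tetraol F8, and acetylation (Ac2O, pyridine, DMAP) gives 39.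

Further compounds
F1 | step 4 | racemic methyl 4-(TBS-oxy)-6-[(TBS-oxy)methyl]-5-methylcyclohexa-1,4-diene-1-carboxylate | COC(=O)C1=CCC(O[Si](C)(C)C(C)(C)C)=C(C)C1CO[Si](C)(C)C(C)(C)C
F2 | step 4 | racemic [4-(TBS-oxy)-6-[(TBS-oxy)methyl]-5-methylcyclohexa-1,4-dien-1-yl]methanol | OCC1=CCC(O[Si](C)(C)C(C)(C)C)=C(C)C1CO[Si](C)(C)C(C)(C)C
F3 | step 15 | A-yl carboxylic acid | C=C[C@H]1O[Si](C(C)(C)C)(C(C)(C)C)O[C@H]2CC=C(C)[C@H](C(O)=O)[C@@]12C
F4 | step 15 | A-yl (1H-imidazol-1-yl) ketone | C=C[C@H]1O[Si](C(C)(C)C)(C(C)(C)C)O[C@H]2CC=C(C)[C@H](C(=O)n3ccnc3)[C@@]12C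
F5 | step 15 | (2R)-2-[(2S)-2-tert-butyl-4-(A-yl carbonyl)-5-oxo-1,3-dioxolan-4-yl]propanoic acid, C8 configured as in 24 | C=C[C@H]1O[Si](C(C)(C)C)(C(C)(C)C)O[C@H]2CC=C(C)[C@H](C(=O)[C@]3(O[C@H](C(C)(C)C)OC3=O)[C@@H](C)C(O)=O)[C@@]12C
F6 | step 25 | macrocyclic lactone with 2,14-O-di-tert-butylsilylene, 9-O-TBS, 16-O-PMB and the C11=C12 alkene | CC(C)(C)[Si]1(C(C)(C)C)O[C@H]2CC=C(C)[C@@H]3[C@@H](O[Si](C)(C)C(C)(C)C)[C@@]4(O)[C@H](/C=C(COCc5ccc(OC)cc5)\C=C/[C@@H](O1)[C@@]23C)OC(=O)[C@@H]4C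
F7 | step 25 | 11α,12α-epoxide of F6 | CC(C)(C)[Si]1(C(C)(C)C)O[C@H]2C[C@H]6O[C@@]6(C)[C@@H]3[C@@H](O[Si](C)(C)C(C)(C)C)[C@@]4(O)[C@H](/C=C(COCc5ccc(OC)cc5)\C=C/[C@@H](O1)[C@@]23C)OC(=O)[C@@H]4C
F8 | step 25 | macrocyclic 2,8,9,14-tetraol 16-O-PMB ether | O[C@H]1C[C@H]2O[C@@]2(C)[C@@H]2[C@@H](O)[C@@]3(O)[C@H](/C=C(COCc4ccc(OC)cc4)\C=C/[C@@H](O)[C@@]12C)OC(=O)[C@@H]3C
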